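Ring B is disconnected at C10a–C10 and C9–C8a (phenanthrene numbering). The feature used is that ring B is a naphthalen-1(2H)-one whose C9 carbonyl sits peri to the C8 oxygen of ring C, and that the C4a=C10a alkene of ring A holds the ring C aryl group and the C10a side chain cis. A diazoacetyl group on C10a of the finished ring A (N,O-acetal dienone, both stereocentres set, symmetric 3,5-dimethoxyphenyl on C4a) undergoes Wolff rearrangement to an arylvinylketene that closes by 6π-electrocyclisation, forming both bonds and ring B in one operation. Ring A arises from a hexasubstituted biaryl phenol by enantioselective para-hydroxylative dearomatisation; peri-selective O-demethylation finishes.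

Key step: step 8

Remark on locants: ring A carbons carry phenanthrene locants (C1–C4, C4a, C10a) throughout, also before ring B exists.
Assumption (tautomer): the C9-keto/C10-methylene form drawn for the target and for 16 is taken as the stable tautomer; the C9 naphthol form would be the same compound under proton exchange.
Assumption (sense of induction): the (R,R) catalyst of step 5 is written for the 4R series; the sense has to be confirmed on the first run (CD or X-ray), and the (S,S) catalyst is used if it is opposite.

Step 1
Reactants: 1 5-bromo-1,2,3-trimethoxybenzene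
Product: 2 6-bromo-2,3,4-trimethoxybenzaldehyde
Conditions: Cl2CHOMe, TiCl4, CH2Cl2, −10 °C to rt; then H2O
Reagents that add atoms: dichloromethyl methyl ether, COC(Cl)Cl; water, O
Why: Rieche formylation, in which the TiCl4-activated chloromethyl oxocarbenium ion attacks one of the two equivalent free ring carbons (each ortho and para to methoxy groups) and hydrolysis of the α-chloro ether gives the aldehyde.

Step 2
Reactants: 2 6-bromo-2,3,4-trimethoxybenzaldehyde
Product: 3 1-bromo-3,4,5-trimethoxy-2-methylbenzene
Conditions: Et3SiH (3 equiv), CF3CO2H, CH2Cl2, 0 °C to rt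
Reagents that add atoms: none
Why: Ionic hydrogenation, in which the protonated aldehyde and the derived benzylic alcohol give benzylic cations stabilised by the ortho and para methoxy groups, and Et3SiH reduces them to the methyl group without touching the aryl bromide.

Step 3
Reactants: 3 1-bromo-3,4,5-trimethoxy-2-methylbenzene
Product: 5 1-(6-bromo-2-hydroxy-3,4-dimethoxy-5-methylphenyl)ethan-1-one, via trimethoxyaryl methyl ketone 4 (not isolated)
Conditions: AcCl (1.2 equiv), AlCl3 (2.5 equiv), CH2Cl2, 0 °C to rt; then aq. HCl
Reagents that add atoms: acetyl chloride, CC(Cl)=O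
Why: Friedel–Crafts acylation at the single free ring carbon (ortho and para to methoxy groups), after which AlCl3 chelated between the new ketone and the flanking methoxy oxygen cleaves only that methyl ether (chelation-controlled demethylation) and frees the future C1 phenol.

Step 4
Reactants: 5 1-(6-bromo-2-hydroxy-3,4-dimethoxy-5-methylphenyl)ethan-1-one; 6 3,5-dimethoxyphenylboronic acid
Product: 7 1-(3-hydroxy-3',4,5,5'-tetramethoxy-6-methyl-[1,1'-biphenyl]-2-yl)ethan-1-one
Conditions: Pd(OAc)2 (5 mol %), 2-dicyclohexylphosphino-2',6'-dimethoxybiphenyl (SPhos, 10 mol %), K3PO4 (3 equiv), PhMe–H2O (10:1), 100 °C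
Reagents that add atoms: none
Why: Suzuki–Miyaura coupling, in which the bulky electron-rich biarylphosphine lets zerovalent palladium insert into the di-ortho-substituted aryl bromide and the unhindered boronic acid transmetallates readily, the free phenol being tolerated as its phenoxide.

Step 5
Reactants: 7 1-(3-hydroxy-3',4,5,5'-tetramethoxy-6-methyl-[1,1'-biphenyl]-2-yl)ethan-1-one
Product: 8 (4R)-2-acetyl-3-(3,5-dimethoxyphenyl)-4-hydroxy-5,6-dimethoxy-4-methylcyclohexa-2,5-dien-1-one
Conditions: chiral aryl iodide (R,R)-2,2'-[(2-iodo-1,3-phenylene)bis(oxy)]bis[N-(2,4,6-trimethylphenyl)propanamide] (10 mol %), mCPBA (1.3 equiv), MeCN–H2O (9:1), −10 °C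
Reagents that add atoms: water, O
Why: Catalytic enantioselective hydroxylative phenol dearomatisation, in which mCPBA oxidises the aryl iodide to a chiral trivalent iodine species that binds the phenolic oxygen and directs water to one face of the methyl-bearing para carbon (both ortho carbons are substituted and the C2 methoxy group is twisted out of conjugation by its two neighbours), so C4 is set as R under catalyst control.

Step 6
Reactants: 8 (4R)-2-acetyl-3-(3,5-dimethoxyphenyl)-4-hydroxy-5,6-dimethoxy-4-methylcyclohexa-2,5-dien-1-one; 9 4,4-diethoxybutan-1-amine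
Product: 11 (3aS,4aR)-6-acetyl-5-(3,5-dimethoxyphenyl)-8-methoxy-4a-methyl-1,2,3,3a-tetrahydropyrrolo[2,1-b][1,3]benzoxazol-7(4aH)-one, via open-chain vinylogous amide 10 (not isolated)
Conditions: 9 (1.5 equiv), MeOH, 40 °C; concentrate; then CF3CO2H (3 equiv), CH2Cl2, 0 °C to rt
Reagents that add atoms: none
Why: Addition–elimination of the primary amine at C3 (β-carbon of the C1 enone, methoxide leaving; vinylogous ester to vinylogous amide) is followed by acid-induced N-acyliminium-type closure, in which the nitrogen captures the unmasked aldehyde carbon and the C4 hydroxyl traps the cyclic iminium ion, the aminal centre equilibrating under acid to the S isomer whose pyrrolidine C–C bond lies anti to the C4 methyl (aminal H cis to that methyl) on the cis-fused bicycle.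

Step 7
Reactants: 11 (3aS,4aR)-6-acetyl-5-(3,5-dimethoxyphenyl)-8-methoxy-4a-methyl-1,2,3,3a-tetrahydropyrrolo[2,1-b][1,3]benzoxazol-7(4aH)-one
Product: 13 (3aS,4aR)-6-(2-diazoacetyl)-5-(3,5-dimethoxyphenyl)-8-methoxy-4a-methyl-1,2,3,3a-tetrahydropyrrolo[2,1-b][1,3]benzoxazol-7(4aH)-one, via trifluoroacetyl diketone 12 (not isolated)
Conditions: LiN(SiMe3)2 (1.1 equiv), THF, −78 °C; CF3CO2CH2CF3 (1.2 equiv); AcOH quench; then MsN3 (1.5 equiv), Et3N (1.5 equiv), H2O (1 equiv), MeCN, rt
Reagents that add atoms: methanesulfonyl azide, CS(=O)(=O)N=[N+]=[N-]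
Why: Detrifluoroacetylative diazo transfer (a Regitz-type diazo transfer through a trifluoroacetyl-activated ketone), in which the acetyl methyl is the only enolisable position, its lithium enolate is trifluoroacetylated, and the activated 1,3-diketone takes the diazo group from MsN3 while the trifluoroacetyl group leaves as the N-acyl sulfonamide.

Step 8
Reactants: 13 (3aS,4aR)-6-(2-diazoacetyl)-5-(3,5-dimethoxyphenyl)-8-methoxy-4a-methyl-1,2,3,3a-tetrahydropyrrolo[2,1-b][1,3]benzoxazol-7(4aH)-one
Product: 16 8-O-methyl ether of the target (C9 keto tautomer; 4R and aminal S), via arylvinylketene 14 (not isolated), via ring-C-dearomatised cyclohexadienone 15 (not isolated)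
Conditions: PhMe (0.005 M), 150 °C, sealed vessel (microwave), 20 min, exclusion of light
Reagents that add atoms: none
Why: Heating expels N2 from the s-cis diazoketone with concerted 1,2-shift of the alkenyl carbon C10a to the diazo carbon (Wolff rearrangement, new C10a–C10 bond), giving ketene 14 whose carbonyl carbon becomes C9. Because C10a and C4a are joined by the ring A double bond, the ketene and the aryl group are held cis, so the C9=C10, C10a=C4a and C4b=C8a π bonds form a hexatriene that closes thermally by disrotatory 6π-electrocyclisation (C9–C8a bond, six-membered ring B) to dienone 15. Hydrogen transfer from C8a to C10 (suprafacial 1,5-shift, or enolisation and ketonisation through the C9 naphthol) restores ring C and leaves the C9 ketone and the C10 methylene. The closest known reaction type is the Wolff rearrangement–electrocyclisation benzannulation that converts cis-β-aryl-α,β-unsaturated diazoketones into 1-naphthols. No stereocentre is made (C8a of 15 is transient), C4 and the aminal carbon are not touched, and no regiochemical choice exists because both ortho carbons of the 3,5-dimethoxyphenyl ring are equivalent and activated by the methoxy groups. Metal-free thermal initiation in dilute aprotic solution is chosen to avoid carbenoid insertion into the aryl C–H bond (which would join C10 to C8a) and the light-induced rearrangement of the cross-conjugated dienone.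

Step 9
Reactants: 16 8-O-methyl ether of the target
Product: 17 target CNP0528850.1
Conditions: BCl3 (3 equiv), CH2Cl2, −78 to −30 °C; then H2O
Reagents that add atoms: none
Why: Chelation-controlled ether cleavage, in which BCl3 held between the C9 ketone and the peri C8 methoxy oxygen (six-membered chelate) delivers chloride to that methyl group only, the unchelated C6 ether and the C2 enol ether reacting more slowly, and any Lewis-acid opening of the N,O-acetal reclosing to the same thermodynamic isomer on work-up.

Compound list
1 | 5-bromo-1,2,3-trimethoxybenzene | COc1cc(Br)cc(OC)c1OC | starting material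
2 | 6-bromo-2,3,4-trimethoxybenzaldehyde | COc1cc(Br)c(C=O)c(OC)c1OC | intermediate
3 | 1-bromo-3,4,5-trimethoxy-2-methylbenzene | COc1cc(Br)c(C)c(OC)c1OC | intermediate
4 | 1-(6-bromo-2,3,4-trimethoxy-5-methylphenyl)ethan-1-one (not isolated) | COc1c(C(C)=O)c(Br)c(C)c(OC)c1OC | intermediate
5 | 1-(6-bromo-2-hydroxy-3,4-dimethoxy-5-methylphenyl)ethan-1-one | CC(=O)c1c(O)c(OC)c(OC)c(C)c1Br | intermediate
6 | 3,5-dimethoxyphenylboronic acid | COc1cc(OC)cc(B(O)O)c1 | starting material
7 | 1-(3-hydroxy-3',4,5,5'-tetramethoxy-6-methyl-[1,1'-biphenyl]-2-yl)ethan-1-one | CC(=O)c1c(O)c(OC)c(OC)c(C)c1-c1cc(OC)cc(OC)c1 | intermediate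
8 | (4R)-2-acetyl-3-(3,5-dimethoxyphenyl)-4-hydroxy-5,6-dimethoxy-4-methylcyclohexa-2,5-dien-1-one | COC1=C(OC)[C@@](O)(C)C(c2cc(OC)cc(OC)c2)=C(C(C)=O)C1=O | intermediate
9 | 4,4-diethoxybutan-1-amine | CCOC(CCCN)OCC | starting material
10 | (4R)-2-acetyl-5-[(4,4-diethoxybutyl)amino]-3-(3,5-dimethoxyphenyl)-4-hydroxy-6-methoxy-4-methylcyclohexa-2,5-dien-1-one (not isolated) | COC1=C(NCCCC(OCC)OCC)[C@@](O)(C)C(c2cc(OC)cc(OC)c2)=C(C(C)=O)C1=O | intermediate
11 | (3aS,4aR)-6-acetyl-5-(3,5-dimethoxyphenyl)-8-methoxy-4a-methyl-1,2,3,3a-tetrahydropyrrolo[2,1-b][1,3]benzoxazol-7(4aH)-one (ring A dienone with the pyrrolidine-fused oxazolidine, N on C3, O on C4) | COC1=C2N3CCC[C@@H]3O[C@]2(C)C(c2cc(OC)cc(OC)c2)=C(C(C)=O)C1=O | intermediate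
12 | 6-(4,4,4-trifluoro-3-oxobutanoyl) analogue of 11 (not isolated) | COC1=C2N3CCC[C@@H]3O[C@]2(C)C(c2cc(OC)cc(OC)c2)=C(C(=O)CC(=O)C(F)(F)F)C1=O | intermediate
13 | 6-(2-diazoacetyl) analogue of 11 (3aS,4aR; precursor of the key step) | COC1=C2N3CCC[C@@H]3O[C@]2(C)C(c2cc(OC)cc(OC)c2)=C(C(=O)C=[N+]=[N-])C1=O | intermediate
14 | 6-(2-oxoethenyl) ketene derived from 13 (not isolated) | COC1=C2N3CCC[C@@H]3O[C@]2(C)C(c2cc(OC)cc(OC)c2)=C(C=C=O)C1=O | intermediate
15 | 8a-H cyclohexadienone from 6π closure, C4a=C4b and C10=C10a double bonds, C8a configuration not defined (not isolated) | COC1=C2N3CCC[C@@H]3O[C@]2(C)C2=C3C=C(OC)C=C(OC)C3C(=O)C=C2C1=O | intermediate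
16 | (4R)-2,6,8-trimethoxy-4-methyl-4,10-dihydrophenanthrene-1,9-dione bridged from N on C3 to O on C4 by an (S)-pyrrolidin-2-yl N,O-acetal (8-O-methyl ether of the target) | COC1=C2N3CCC[C@@H]3O[C@]2(C)C2=C(CC(=O)c3c(OC)cc(OC)cc32)C1=O | intermediate
17 | CNP0528850.1: (4R)-8-hydroxy-2,6-dimethoxy-4-methyl-4,10-dihydrophenanthrene-1,9-dione bridged from N on C3 to O on C4 by an (S)-pyrrolidin-2-yl N,O-acetal | COC1=C2N3CCC[C@@H]3O[C@]2(C)C2=C(CC(=O)c3c(O)cc(OC)cc32)C1=O | target

Total step count: 9 steps.
Longest linear sequence: 9 steps (1 to 17); 6 and 9 are commercial and enter directly.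

Steps most likely to fail

1. Step 8. After loss of N2 the carbene or the ketene may react before ring B closes: insertion into the neighbouring aryl C–H bond, ylide formation with the C1 carbonyl, or ketene dimerisation if the twisted aryl ring is slow to become coplanar. Fallback, setting out from 13 and coming back at 16: 13 is rearranged with catalytic PhCO2Ag and Et3N in THF–H2O at room temperature in the dark (Arndt–Eistert homologation, ketene trapped by water) to give the homologated carboxylic acid F1. Trifluoroacetic anhydride in CH2Cl2 at 0 °C converts F1 into the mixed trifluoroacetic anhydride F2 (not isolated), which acylates the ortho carbon of the 3,5-dimethoxyphenyl ring intramolecularly (Friedel–Crafts acylation) to give 16. The two bonds are then made one after the other, C10a–C10 by the rearrangement and C9–C8a by electrophilic substitution.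

2. Step 5. Water may add to the methoxy-bearing ortho carbon (followed by loss of methanol to an ortho-quinone) instead of C4, and face discrimination by the catalyst may be poor on a hexasubstituted, hydrogen-bonded phenol. Fallback, setting out from 7 and coming back at 8: 7 is oxygenated with singlet oxygen generated from KHSO5 (as the triple salt 2KHSO5·KHSO4·K2SO4) and NaHCO3 in MeCN–H2O. Addition across C1 and C4 of the phenolate gives the racemic 4-hydroperoxy dienone F3, which Me2S reduces to the racemic quinol F4. F4 is separated by preparative chromatography on a chiral stationary phase, and the R enantiomer is 8.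

3. Step 6. The amine may add at another electrophilic carbon (conjugate addition at C4a, condensation at the acetyl group), or the acid stage may ionise the tertiary carbinol before the N,O-acetal closes. Fallback, setting out from 8 and coming back at 11: 8 is stirred with 1-pyrroline (released in solution from its commercial trimer) in MeOH at room temperature. Reversible addition of the C4 hydroxyl across the C=N bond gives the hemiaminal ether F5 (not isolated), whose N–H displaces the C3 methoxy group by intramolecular addition–elimination to close the oxazolidine and give 11 without an acid stage.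

Further compounds
F1 | step 8 | homologated acid, C10a–CH2–CO2H analogue of 13 (3aS,4aR) | COC1=C2N3CCC[C@@H]3O[C@]2(C)C(c2cc(OC)cc(OC)c2)=C(CC(=O)O)C1=O
F2 | step 8 | mixed trifluoroacetic anhydride of F1 (not isolated) | COC1=C2N3CCC[C@@H]3O[C@]2(C)C(c2cc(OC)cc(OC)c2)=C(CC(=O)OC(=O)C(F)(F)F)C1=O
F3 | step 5 | racemic 2-acetyl-3-(3,5-dimethoxyphenyl)-4-hydroperoxy-5,6-dimethoxy-4-methylcyclohexa-2,5-dien-1-one | COC1=C(OC)C(OO)(C)C(c2cc(OC)cc(OC)c2)=C(C(C)=O)C1=O
F4 | step 5 | racemic 2-acetyl-3-(3,5-dimethoxyphenyl)-4-hydroxy-5,6-dimethoxy-4-methylcyclohexa-2,5-dien-1-one | COC1=C(OC)C(O)(C)C(c2cc(OC)cc(OC)c2)=C(C(C)=O)C1=O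
F5 | step 6 | (4R)-4-(pyrrolidin-2-yloxy) hemiaminal ether of 8, aminal configuration not defined (not isolated) | COC1=C(OC)[C@@](OC2CCCN2)(C)C(c2cc(OC)cc(OC)c2)=C(C(C)=O)C1=O
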